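Starting material plus target came to 101 % at the last epsilon reading, so the meeting agreed that in these flasks one can be read from the other.

the same everywhere: starting material 26 mM; free catalyst 0.1 mol%
- gamma: second substrate 0.25 equiv; temperature 0 °C; run made earlier
- epsilon: second substrate 0.38 equiv; temperature 18 °C; run made earlier
- Saturday's: second substrate 0.500 equiv; temperature 5 °C; time 40 h
- Thursday's: second substrate 0.500 equiv; temperature 30 °C; time 40 h

| run | time / h | target / % | catalyst intermediate A / % | starting material / % |
|---|---|---|---|---|
| gamma | 1.50 | 0 | 3 | 102 |
| gamma | 5.00 | 0 | 0 | 98 |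
| gamma | 8.00 | 1 | 0 | 99 |
| gamma | 12.0 | 2 | 3 | 99 |
| gamma | 20.0 | 1 | 1 | 100 |
| gamma | 25.0 | 3 | 0 | 94 |
| epsilon | 1.00 | 3 | 1 | 97 |
| epsilon | 1.50 | 2 | 0 | 99 |
| epsilon | 2.50 | 8 | 2 | 93 |
| epsilon | 4.00 | 9 | 1 | 91 |
| epsilon | 8.00 | 12 | 0 | 86 |
| epsilon | 12.0 | 20 | 0 | 81 |

(each reading ± 1.5 percentage points)

- a reading or a percentage of target counts all its forms, free or not

- which of these there is most of at the end, counted by the starting material in it, Saturday's (starting material / catalyst intermediate A / target)
- which of these there is most of at the end, counted by the starting material in it, Thursday's (starting material / catalyst intermediate A / target)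
- amount of the one of these that there is most of at the end, in percent of the starting material charged, Saturday's
- amount of the one of these that there is most of at the end, in percent of the starting material charged, Thursday's

The bench chemist reported 200 turnovers in the epsilon run by 12.0 h. She named this count the turnover number N, the percentage of target made divided by the percentage of catalyst charged. She argued that N is what to watch at so small a loading. If catalyst is being lost, she said, N taken per catalyst lost is the rate of making target over the rate of losing catalyst, so time drops out of it.

The forecast was then tabled: starting material the most in Saturday's flask at 85 %, and target the most in Thursday's at 75 %, on the ground that at the higher temperature “conversion would be high by 40 h”. The bench chemist accepted Saturday's figure. For Thursday's she reckoned that the forecast asks for N of 750, more than the epsilon count, and she asked whether the catalyst lasts that long. The meeting minuted that on Thursday's flask the thing to watch is whether target stops rising.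

Saturday's flask ended with starting material at 87.6 %, and Thursday's with starting material at 74.1 %, more than its target at 25.8 %.

catalyst intermediate A → free catalyst + target (k = 11.3 h⁻¹, Ea = 89.0 kJ mol⁻¹); crystals ⇌ target, rate k2*(cs2 - [target]) while solid is left; crystals form when [target] > cs2 (solubility = 0.490 mM, k = 0.264 h⁻¹); catalyst intermediate B → free catalyst + second product (k = 168 h⁻¹, Ea = 66.0 kJ mol⁻¹); second substrate + free catalyst ⇌ catalyst intermediate B (K = 42.6 M⁻¹, k = 44100 M⁻¹ h⁻¹, Ea = 36.0 kJ mol⁻¹, ΔH = −46.0 kJ mol⁻¹); catalyst intermediate A → spent catalyst (k = 0.0275 h⁻¹, Ea = 102 kJ mol⁻¹); starting material + free catalyst ⇌ catalyst intermediate A (K = 22.7 M⁻¹, k = 20100 M⁻¹ h⁻¹, Ea = 52.0 kJ mol⁻¹, ΔH = 14.0 kJ mol⁻¹); (constants at 5 °C) At the end Thursday's flask had >99.9 % of its catalyst spent, and its N stood at 258. Per catalyst lost, N was 411 in Saturday's flask and 411 in its neighbour at the same temperature with 100 mM of starting material. The conversion of catalyst intermediate A into spent catalyst is the main reason Thursday's flask stalled: with that step taken away, its starting material ends at 0.0157 % instead of 74.1 %.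

The numbers in the tables are simulated on assumed constants; noise was put on by code.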